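A small charge of starting material, the limiting reagent, sits with 1.80 equiv of partner in a closed, stirred flask, and I want to know where that charge stands at 20 h.

in all of them: starting material 0.050 M

|  | partner | remark | time |
|---|---|---|---|
| spring | 1.8 equiv | the very flask that is asked about, followed so far |  |
| noon | 2.7 equiv | run made earlier |  |
| flask | 1.80 equiv |  | 20 h |

| run | time / h | intermediate A / % | isomer of the product / % | target / % | starting material / % | intermediate B / % | intermediate C / % |
|---|---|---|---|---|---|---|---|
| spring | 0.500 | 5 | 0 | 1 | 100 | 3 | 0 |
| spring | 1.00 | 1 | 0 | 4 | 100 | 1 | 0 |
| spring | 2.50 | 5 | 0 | 0 | 95 | 0 | 0 |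
| spring | 6.00 | 10 | 0 | 0 | 90 | 2 | 1 |
| noon | 4.00 | 7 | 1 | 0 | 93 | 0 | 0 |
| noon | 8.00 | 9 | 0 | 3 | 89 | 3 | 0 |
| noon | 10.0 | 14 | 0 | 0 | 84 | 2 | 0 |
| noon | 15.0 | 16 | 1 | 0 | 77 | 7 | 0 |

(each reading ± 1.5 percentage points)

- for target the crystals are counted in
- as a solid, counted per litre of solution: crystals
- steps under discussion: starting material -> intermediate A; intermediate A <-> intermediate B; intermediate B -> intermediate C; intermediate C <-> intermediate D; partner + intermediate C -> target; target <-> isomer of the product; crystals <-> target
- a reading or a percentage of intermediate C is of its free form alone

- where most of what was charged as starting material, at 20 h is found (intermediate B / isomer of the product / intermediate A / starting material / intermediate C / target)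
- the largest share itself, whichever of these holds it, in percent of the starting material charged

I turn the readings into times. The noon run has 77% of its starting material left at 15.0 h, a first-order loss of 0.0174 h⁻¹. The spring run at 6.00 h reads 0.0176 h⁻¹, about the same at a different partner charge, so I carry the noon value over to the flask. That makes 39.8 h the feed half-life, the first-order half-life in which the fraction of starting material left halves.

The ladder, fastest first. Intermediate B in the noon run at 7% after 15.0 h, one rough reading, puts the forward half-life of intermediate A near 19.4 h, shorter than the feed half-life, yet in that reading intermediate A still stands above intermediate B. Next comes the feed: the flask runs for half a feed half-life, so I expect 70.6% of the charge left as starting material. That estimate leaves 29.4% of the charge to be shared among the other species in this flask, less than what stays, so my answer is starting material. For the last rung I can read no time: in the noon run target and intermediate C both read 0 at 15.0 h.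

The forecast says starting material at 70%, on its own ground: “the two runs lie on one curve”.

The flask gives starting material at 70.9%.

    starting material → intermediate A (k = 2.86 × 10⁻⁴ min⁻¹)
    intermediate A ⇌ intermediate B (K = 23.1, k = 7.07 × 10⁻⁴ min⁻¹)
    intermediate B → intermediate C (k = 4.21 × 10⁻⁴ min⁻¹)
    intermediate C ⇌ intermediate D (K = 0.432, k = 4.53 × 10⁻⁴ min⁻¹)
    partner + intermediate C → target (k = 0.0170 M⁻¹ min⁻¹)
    target ⇌ isomer of the product (K = 1.47, k = 0.00176 min⁻¹)
    crystals ⇌ target, rate k7*(cs7 - [target]) while solid is left; crystals form when [target] > cs7 (solubility = 1.30 mM, k = 0.0903 min⁻¹)

This flask has not come to rest at 20 h: intermediate A is still made 1.52 times faster than it is used up. The neighbour flask, with the same charges but read at 48.0 h, holds 43.9% starting material, where the feed half-life gives 43.3%. Ten times the time takes starting material in the flask down to 3.23% and partner to 56.7% of its charge, and lifts target from 0.380% to 74.1%, of which 71.4% is crystals, while intermediate B stands at 8.38%.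

The data come from a simulation from invented constants, and the scatter is random.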